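## Retrosynthetic overview

1. Scirpusin A is opened at the O1–C2 ether bond of the dihydrofuran, giving an achiral ortho-hydroxy triarylethylene hexaphenol. The forward step is an enantioselective acid-catalysed ring closure that makes the only new ring and both stereocentres, and it comes last.
2. The hexaphenol comes from its hexa-silyl ether by one fluoride deprotection.
3. The triarylethylene is cut at the ring A–C3 bond: a 2-lithiated, silylated resveratrol adds to a deoxybenzoin, followed by dehydration.
4. The deoxybenzoin comes from 3',5'-dihydroxyacetophenone and 4-bromocatechol by ketone α-arylation; the aryl bromide comes from resveratrol by silylation and bromination.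
5. All three benzene rings and the stilbene are bought; no ring other than the dihydrofuran is formed.

Assumption: the sense of induction of the new cyclisation cannot be predicted, so the enantiomer of the acid that leads to the (2S,3S) series is assigned from the first run.

Abbreviations: TBS = tert-butyldimethylsilyl, TBSO = TBS ether. Ring A is the resorcinol ring of resveratrol that becomes the benzo ring. C2 and C3 are the dihydrofuran carbons of the target, which is (2S,3S), trans.

## Route

Step 1
Reactants: 1 resveratrol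
Product: 2 tri-O-TBS-resveratrol [(E)-3,5,4'-tris(TBSO)stilbene]
Conditions: TBSCl (3.6 equiv), imidazole (7.5 equiv), DMF, rt, 12 h
Reagents that add atoms: TBSCl (tert-butyldimethylsilyl chloride), CC(C)(C)[Si](C)(C)Cl
Why: Imidazole-promoted silylation of phenols gives aryl silyl ethers that tolerate organolithium chemistry and are later removed by fluoride without acid.

Step 2
Reactants: 2 tri-O-TBS-resveratrol
Product: 3 2-bromo-tri-O-TBS-resveratrol [(E)-2-bromo-3,5,4'-tris(TBSO)stilbene; bromine on ring A ortho to the vinyl group]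
Conditions: NBS (1.02 equiv), MeCN/CH2Cl2 (1:1), −20 → 0 °C, dark
Reagents that add atoms: NBS (N-bromosuccinimide), O=C1CCC(=O)N1Br
Why: Electrophilic aromatic bromination goes to the ring A position ortho to the vinyl group (C2 = C6 by symmetry), which is para to one silyloxy group and ortho to the other, while C4 is buried between two TBS ethers and the other ring has only one donor.

Step 3
Reactants: 4 3',5'-dihydroxyacetophenone
Product: 5 3',5'-bis(TBSO)acetophenone
Conditions: TBSCl (2.4 equiv), imidazole (5 equiv), DMF, rt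
Reagents that add atoms: TBSCl (tert-butyldimethylsilyl chloride), CC(C)(C)[Si](C)(C)Cl
Why: Standard phenol silylation; the methyl ketone is untouched.

Step 4
Reactants: 6 4-bromocatechol
Product: 7 4-bromo-1,2-bis(TBSO)benzene
Conditions: TBSCl (2.4 equiv), imidazole (5 equiv), DMF, rt
Reagents that add atoms: TBSCl (tert-butyldimethylsilyl chloride), CC(C)(C)[Si](C)(C)Cl
Why: Standard phenol silylation masks the catechol for the palladium step.

Step 5
Reactants: 5 3',5'-bis(TBSO)acetophenone (1.2 equiv), 7 4-bromo-1,2-bis(TBSO)benzene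
Product: 8 deoxybenzoin 2-[3,4-bis(TBSO)phenyl]-1-[3,5-bis(TBSO)phenyl]ethan-1-one
Conditions: Pd(OAc)2 (2 mol%), 2-(dicyclohexylphosphino)-2'-methylbiphenyl (4 mol%), K3PO4 (2.3 equiv), PhMe, 80 °C
Reagents that add atoms: none
Why: Palladium-catalysed ketone α-arylation (Buchwald–Hartwig type) of a methyl ketone with an unhindered aryl bromide; the phosphate base spares the aryl silyl ethers and the bulkier, more acidic product resists a second arylation.

Step 6
Reactants: 3 2-bromo-tri-O-TBS-resveratrol (1.3 equiv), 8 deoxybenzoin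
Product: 11 hexa-O-TBS triarylethylene 1-[3,5-bis(TBSO)phenyl]-1-{2,4-bis(TBSO)-6-[(E)-2-(4-TBSO-phenyl)ethenyl]phenyl}-2-[3,4-bis(TBSO)phenyl]ethene (E/Z mixture at the new double bond), via aryllithium 9 (not isolated), via tertiary carbinol 10 (not isolated)
Conditions: 3, n-BuLi (1.3 equiv), THF, −78 °C, 20 min; cannulate into 8 + LaCl3·2LiCl (1.1 equiv), THF, −78 → 0 °C; then TsOH·H2O (2.0 equiv), 0 → 40 °C
Reagents that add atoms: none
Why: Bromine–lithium exchange, LaCl3·2LiCl-promoted 1,2-addition of the aryllithium to the enolisable ketone (Imamoto–Knochel type) and E1 dehydration of the doubly benzylic tertiary carbinol, whose only β-hydrogens sit on the CH2, give a single constitutional alkene whose E/Z ratio does not matter.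

Step 7
Reactants: 11 hexa-O-TBS triarylethylene
Product: 12 seco-scirpusin A hexaphenol 4-{2-(3,5-dihydroxyphenyl)-2-[2,4-dihydroxy-6-[(E)-2-(4-hydroxyphenyl)ethenyl]phenyl]ethenyl}benzene-1,2-diol (E/Z mixture at the triaryl double bond)
Conditions: n-Bu4NF (6.6 equiv), AcOH (6.6 equiv), THF, 0 °C, argon; pH 7 work-up, Sephadex LH-20 (MeOH)
Reagents that add atoms: none
Why: Fluoride cleavage of the six aryl silyl ethers, buffered with AcOH so that neither phenoxide nor strong acid is present to trigger an uncontrolled ring closure.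

Step 8
Reactants: 12 seco-scirpusin A hexaphenol
Product: 13 scirpusin A [(2S,3S)-2-(3,4-dihydroxyphenyl)-3-(3,5-dihydroxyphenyl)-4-[(E)-2-(4-hydroxyphenyl)ethenyl]-2,3-dihydro-1-benzofuran-6-ol]
Conditions: 3,3'-bis(2,4,6-triisopropylphenyl)-1,1'-binaphthyl-2,2'-diyl hydrogen phosphate (10 mol%; the enantiomer that furnishes the drawn configuration), EtOAc/PhMe (1:1), 0.02 M, 4 Å MS, 0 °C → rt, argon, dark
Reagents that add atoms: none
Why: Proposed new method: a chiral phosphoric acid-catalysed enantioselective 5-endo hydroalkoxylation (cycloisomerisation) of an ortho-hydroxyaryl triarylethylene, in which the acid hydrogen-bonds through P=O to the ring A ortho-hydroxyl and delivers its proton to the adjacent alkene carbon inside the chiral pocket (setting C3), while the developing benzylic cation, stabilised as a para-quinone methide by the catechol para-oxygen, is captured within the same ion pair by the phosphate-activated phenol oxygen anti to the C3 aryl (forming O1–C2, setting C2, trans); the E and Z isomers of 12 interconvert by reversible protonation at the other alkene carbon through the ring A ortho-quinone methide, so the mixture converges; the closest known reaction types are chiral Brønsted acid-catalysed asymmetric intramolecular hydroalkoxylation of alkenols and chiral phosphoric acid-catalysed oxa-conjugate additions to para-quinone methides generated in situ, and the racemic version is the quinone methide ring closure of stilbene dimer biosynthesis.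

## Compound list

1 | resveratrol | Oc1ccc(/C=C/c2cc(O)cc(O)c2)cc1 | starting material
2 | tri-O-TBS-resveratrol, (E)-3,5,4'-tris(TBSO)stilbene | CC(C)(C)[Si](C)(C)Oc1ccc(/C=C/c2cc(O[Si](C)(C)C(C)(C)C)cc(O[Si](C)(C)C(C)(C)C)c2)cc1 | intermediate
3 | (E)-2-bromo-3,5,4'-tris(TBSO)stilbene | CC(C)(C)[Si](C)(C)Oc1ccc(/C=C/c2cc(O[Si](C)(C)C(C)(C)C)cc(O[Si](C)(C)C(C)(C)C)c2Br)cc1 | intermediate
4 | 3',5'-dihydroxyacetophenone | CC(=O)c1cc(O)cc(O)c1 | starting material
5 | 3',5'-bis(TBSO)acetophenone | CC(=O)c1cc(O[Si](C)(C)C(C)(C)C)cc(O[Si](C)(C)C(C)(C)C)c1 | intermediate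
6 | 4-bromocatechol (4-bromobenzene-1,2-diol) | Oc1ccc(Br)cc1O | starting material
7 | 4-bromo-1,2-bis(TBSO)benzene | CC(C)(C)[Si](C)(C)Oc1ccc(Br)cc1O[Si](C)(C)C(C)(C)C | intermediate
8 | 2-[3,4-bis(TBSO)phenyl]-1-[3,5-bis(TBSO)phenyl]ethan-1-one | CC(C)(C)[Si](C)(C)Oc1cc(cc(O[Si](C)(C)C(C)(C)C)c1)C(=O)Cc1ccc(O[Si](C)(C)C(C)(C)C)c(O[Si](C)(C)C(C)(C)C)c1 | intermediate
9 | aryllithium from 3 (lithium in place of bromine; not isolated) | [Li]c1c(O[Si](C)(C)C(C)(C)C)cc(O[Si](C)(C)C(C)(C)C)cc1/C=C/c1ccc(O[Si](C)(C)C(C)(C)C)cc1 | intermediate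
10 | racemic tertiary carbinol 1-[3,5-bis(TBSO)phenyl]-1-{2,4-bis(TBSO)-6-[(E)-2-(4-TBSO-phenyl)ethenyl]phenyl}-2-[3,4-bis(TBSO)phenyl]ethan-1-ol (not isolated) | OC(Cc1ccc(O[Si](C)(C)C(C)(C)C)c(O[Si](C)(C)C(C)(C)C)c1)(c1cc(O[Si](C)(C)C(C)(C)C)cc(O[Si](C)(C)C(C)(C)C)c1)c1c(O[Si](C)(C)C(C)(C)C)cc(O[Si](C)(C)C(C)(C)C)cc1/C=C/c1ccc(O[Si](C)(C)C(C)(C)C)cc1 | intermediate
11 | hexa-O-TBS triarylethylene (E/Z mixture at the triaryl double bond, left undefined; styryl double bond E) | C(=Cc1ccc(O[Si](C)(C)C(C)(C)C)c(O[Si](C)(C)C(C)(C)C)c1)(c1cc(O[Si](C)(C)C(C)(C)C)cc(O[Si](C)(C)C(C)(C)C)c1)c1c(O[Si](C)(C)C(C)(C)C)cc(O[Si](C)(C)C(C)(C)C)cc1/C=C/c1ccc(O[Si](C)(C)C(C)(C)C)cc1 | intermediate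
12 | seco-scirpusin A hexaphenol (E/Z mixture at the triaryl double bond, left undefined; styryl double bond E) | Oc1ccc(C=C(c2cc(O)cc(O)c2)c2c(O)cc(O)cc2/C=C/c2ccc(O)cc2)cc1O | intermediate
13 | scirpusin A, (2S,3S)-trans | Oc1ccc(/C=C/c2cc(O)cc3c2[C@H](c2cc(O)cc(O)c2)[C@@H](c2ccc(O)c(O)c2)O3)cc1 | target

## Step count and risks

Total steps: 8. Longest linear sequence: 5 steps (1 → 2 → 3 → 11 → 12 → 13 through steps 1, 2, 6, 7 and 8; the branch 4 → 5 → 8 → 11 → 12 → 13 through steps 3, 5, 6, 7 and 8 is equally long).

The step most likely to fail is the new cyclisation, step 8. Its risks are: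
- the phosphoric acid may be too weak or too poorly organised in a solvent that dissolves a hexaphenol;
- the styryl double bond may attack the benzylic cation through carbon and give an indane instead of the ether;
- the product may racemise by reversible ring opening;
- the face selectivity is untested.

Catalyst acidity and confinement (for example the N-triflyl phosphoramide analogue) are the first variables to screen. The fallback with known chemistry sets out from 12: an achiral acid (diphenyl phosphate, 10 mol%, EtOAc, rt) effects the same quinone methide ring closure without enantiocontrol and gives the racemic trans product, that is 13 together with its mirror image ent-scirpusin A F1. The two are separated by preparative HPLC on an amylose tris(3,5-dimethylphenylcarbamate) phase, which returns to the route at 13.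

The second is step 6. The hindered, ortho-silyloxy aryllithium 9 may undergo a 1,3 oxygen-to-carbon silyl shift, the deoxybenzoin may simply be enolised, and addition of a 2,6-disubstituted aryl nucleophile is slow. The fallback sets out from 8 and 3 and avoids any aryl-metal nucleophile. Ketone 8 is condensed with p-toluenesulfonyl hydrazide (dioxane, 70 °C) to the N-tosylhydrazone F2. F2 is then coupled with bromide 3 under Pd2(dba)3 (2 mol%), XPhos (8 mol%) and LiOtBu (2.5 equiv) in dioxane at 100 °C. Palladium carbene formation, aryl migration and β-hydride elimination (Barluenga coupling) give 11 directly, where the fallback rejoins the route. Any silyl ether lost to the alkoxide base does no harm, because step 7 removes them all.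

The third is step 5, where four aryl silyl ethers meet a basic palladium coupling and double arylation or desilylation can erode the yield. The fallback sets out from 3, 5 and 7 and reverses the order of bond formation. Aryllithium 9, made from 3 as in step 6, is added to acetophenone 5 in the presence of LaCl3·2LiCl to give the tertiary carbinol F3. F3 is dehydrated in the same flask with TsOH·H2O to the 1,1-diarylethylene F4. A Mizoroki–Heck arylation of F4 with bromide 7 (Pd(OAc)2, P(t-Bu)3·HBF4, Cy2NMe, dioxane, 100 °C) then gives 11, where the route is rejoined without passing through ketone 8.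

Further compounds
F1 | step 8 | ent-scirpusin A, (2R,3R)-trans | Oc1ccc(/C=C/c2cc(O)cc3c2[C@@H](c2cc(O)cc(O)c2)[C@H](c2ccc(O)c(O)c2)O3)cc1
F2 | step 6 | N-tosylhydrazone of ketone 8 | Cc1ccc(cc1)S(=O)(=O)NN=C(Cc1ccc(O[Si](C)(C)C(C)(C)C)c(O[Si](C)(C)C(C)(C)C)c1)c1cc(O[Si](C)(C)C(C)(C)C)cc(O[Si](C)(C)C(C)(C)C)c1
F3 | step 5 | racemic tertiary carbinol 1-[3,5-bis(TBSO)phenyl]-1-{2,4-bis(TBSO)-6-[(E)-2-(4-TBSO-phenyl)ethenyl]phenyl}ethan-1-ol | CC(O)(c1cc(O[Si](C)(C)C(C)(C)C)cc(O[Si](C)(C)C(C)(C)C)c1)c1c(O[Si](C)(C)C(C)(C)C)cc(O[Si](C)(C)C(C)(C)C)cc1/C=C/c1ccc(O[Si](C)(C)C(C)(C)C)cc1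
F4 | step 5 | 1,1-diarylethylene 1-[3,5-bis(TBSO)phenyl]-1-{2,4-bis(TBSO)-6-[(E)-2-(4-TBSO-phenyl)ethenyl]phenyl}ethene | C=C(c1cc(O[Si](C)(C)C(C)(C)C)cc(O[Si](C)(C)C(C)(C)C)c1)c1c(O[Si](C)(C)C(C)(C)C)cc(O[Si](C)(C)C(C)(C)C)cc1/C=C/c1ccc(O[Si](C)(C)C(C)(C)C)cc1
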